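**Plan**

- Cuts, in retrosynthetic order: the formyl carbon on the vinyl group (C–CHO back to C–I, then C–B), the C3 ester, the C2–C3 bond of the dihydrofuran ring, then the allenyl ether, the side-chain ester and the ring formyl group of a 4-hydroxyacetophenone core.
- Enabling feature: C2 carries the ring oxygen O1 and a 1-substituted vinyl group and is bonded to the benzylic carbinol carbon C3. This O–C(allyl)–C(OH)–aryl array is what a γ-aryloxy allylmetal leaves on adding to an ortho aldehyde, and the substituted vinyl carbon maps onto the central carbon of an allene.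
- Forward order: the benzene ring is bought, formylated ortho to the phenol, O-propargylated, reduced at the ketone, isomerised to the aryloxyallene and esterified. The dihydrofuran ring, the only ring made, closes in the copper–boryl step.
- Finish: acylation at C3, exchange of boron for iodine, then reductive carbonylation to the enal.
- Stereochemistry: the side-chain (R) centre comes from Noyori–Ikariya transfer hydrogenation. C2 and C3 are set together in the key step, cis by the cyclic transition state and (2R,3R) by the chiral bisphosphine on copper.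

Key step: step 8

Assumption: which antipode of the bisphosphine leads to the (2R,3R) series cannot be predicted safely for this substrate. It is fixed by a trial with both antipodes; the two cis products are diastereomers of each other because of the side-chain centre.

Remark: ring numbering is that of 1-benzofuran (O1, C2, C3, C3a, C4–C7, C7a). The descriptor at C2 becomes S in iodide 16 only because iodine raises the CIP priority of the vinyl carbon; the geometry does not change.

**Route**

Step 1
Reactants: 1 4'-hydroxyacetophenone
Product: 3 5-acetyl-2-hydroxybenzaldehyde, via 5-acetylsalicyl alcohol 2 (not isolated)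
Conditions: MgCl2 (1.5 equiv), Et3N (3.75 equiv), (CH2O)n (7 equiv), MeCN, reflux; then 1 M HCl
Reagents that add atoms: formaldehyde (from paraformaldehyde), C=O
Why: Magnesium-mediated ortho-formylation (Casnati–Skattebøl reaction): the chloromagnesium phenoxide of 1 takes up formaldehyde at the carbon next to oxygen (the para position is blocked by the acetyl group) and the salicyl alkoxide 2 is oxidised in the flask by a second formaldehyde through an Oppenauer-type hydride transfer.

Step 2
Reactants: 3 5-acetyl-2-hydroxybenzaldehyde; 4 propargyl bromide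
Product: 5 5-acetyl-2-(prop-2-yn-1-yloxy)benzaldehyde
Conditions: K2CO3 (1.5 equiv), DMF, rt
Reagents that add atoms: propargyl bromide 4, C#CCBr
Why: Williamson ether synthesis: the phenoxide, made more acidic by the ortho formyl and para acetyl groups, displaces bromide from the primary propargylic carbon by SN2.

Step 3
Reactants: 5 5-acetyl-2-(prop-2-yn-1-yloxy)benzaldehyde
Product: 6 1-[3-(dimethoxymethyl)-4-(prop-2-yn-1-yloxy)phenyl]ethan-1-one
Conditions: HC(OMe)3 (1.2 equiv), PPTS (5 mol %), MeOH, rt; Et3N quench
Reagents that add atoms: trimethyl orthoformate, COC(OC)OC; methanol, CO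
Why: Acid-catalysed acetalisation with orthoformate as water scavenger: the aldehyde reacts far faster than the aryl methyl ketone, which is deactivated further by the para ether oxygen, so quenching once 5 is consumed should leave the acetyl group free.

Step 4
Reactants: 6 1-[3-(dimethoxymethyl)-4-(prop-2-yn-1-yloxy)phenyl]ethan-1-one
Product: 7 (1R)-1-[3-(dimethoxymethyl)-4-(prop-2-yn-1-yloxy)phenyl]ethan-1-ol
Conditions: RuCl[(R,R)-TsDPEN](p-cymene) (1 mol %), HCO2Na (5 equiv), H2O/MeOH (1:1), 40 °C
Reagents that add atoms: none
Why: Noyori–Ikariya asymmetric transfer hydrogenation: the ruthenium hydride with the (R,R)-diamine delivers hydride and proton to the aryl methyl ketone through the outer-sphere six-membered transition state that places the aryl group next to the η6-arene, which gives the (R)-carbinol as with acetophenone, and the near-neutral formate medium leaves the acetal and the alkyne untouched.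

Step 5
Reactants: 7 (1R)-1-[3-(dimethoxymethyl)-4-(prop-2-yn-1-yloxy)phenyl]ethan-1-ol
Product: 8 (1R)-1-[3-(dimethoxymethyl)-4-(propa-1,2-dien-1-yloxy)phenyl]ethan-1-ol
Conditions: KOtBu (1.3 equiv), THF, 0 °C to rt; H2O quench
Reagents that add atoms: none
Why: Base-mediated propargyl-to-allenyl prototropic isomerisation: tert-butoxide removes an OCH2 proton and reprotonation at the alkyne terminus gives the aryloxyallene, the preferred isomer under these conditions, while the carbinol is present only as its alkoxide and the acetal is inert to base, so the (R) centre is not touched.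

Step 6
Reactants: 8 (1R)-1-[3-(dimethoxymethyl)-4-(propa-1,2-dien-1-yloxy)phenyl]ethan-1-ol; 9 isovaleric anhydride
Product: 10 (1R)-1-[3-(dimethoxymethyl)-4-(propa-1,2-dien-1-yloxy)phenyl]ethyl 3-methylbutanoate
Conditions: (iPrCH2CO)2O (1.5 equiv), Et3N (2 equiv), DMAP (10 mol %), CH2Cl2, 0 °C to rt
Reagents that add atoms: isovaleric anhydride 9, CC(C)CC(=O)OC(=O)CC(C)C
Why: DMAP-catalysed acyl transfer from the anhydride to the secondary alcohol (Steglich-type esterification); only the O–H bond reacts, so the (R) configuration is retained, and the amine-buffered medium spares the acetal and the allenyl ether.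

Step 7
Reactants: 10 (1R)-1-[3-(dimethoxymethyl)-4-(propa-1,2-dien-1-yloxy)phenyl]ethyl 3-methylbutanoate
Product: 11 (1R)-1-[3-formyl-4-(propa-1,2-dien-1-yloxy)phenyl]ethyl 3-methylbutanoate
Conditions: PPTS (10 mol %), acetone/H2O (10:1), rt
Reagents that add atoms: water, O
Why: Acid-catalysed acetal hydrolysis: the dimethyl acetal of an electron-rich benzaldehyde ionises readily under PPTS buffering at room temperature, whereas the aryloxyallene (a poorer proton acceptor than an alkoxyallene) and the benzylic ester should need stronger acid to react.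

Step 8
Reactants: 11 (1R)-1-[3-formyl-4-(propa-1,2-dien-1-yloxy)phenyl]ethyl 3-methylbutanoate; 12 bis(pinacolato)diboron
Product: 14 (1R)-1-[(2R,3R)-3-hydroxy-2-[1-(4,4,5,5-tetramethyl-1,3,2-dioxaborolan-2-yl)ethenyl]-2,3-dihydro-1-benzofuran-5-yl]ethyl 3-methylbutanoate, via 3-O-boryl ether 13 (not isolated)
Conditions: CuCl (5 mol %), Ph-BPE (6 mol %; the antipode that leads to the 2R,3R series, fixed per the assumption), NaOtBu (20 mol %), B2pin2 (1.2 equiv), THF, 0 °C to rt; then pH 7 phosphate buffer
Reagents that add atoms: bis(pinacolato)diboron 12, CC1(C)OB(OC1(C)C)B1OC(C)(C)C(C)(C)O1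
Why: Proposed new method: CuCl, NaOtBu and B2pin2 give a bisphosphine-bound copper boryl that adds syn across the terminal C=C of the aryloxyallene with boron going to the central carbon, and the resulting 2-boryl allylcopper (its two σ-forms interconvert by 1,3-shift) attacks the ortho formyl group through its oxygen-bearing γ-carbon in a closed six-membered Cu–O-bridged transition state, after which B2pin2 turns the copper alkoxide over to the O-boryl ether 13, hydrolysed on work-up. The closest known reaction type is the copper–bisphosphine-catalysed enantioselective borylative coupling of allenes with aldehydes and ketones, together with its ring-forming variant on carbon-tethered allenyl ketones; new here are the oxygen-substituted allene as allyl donor and the fused five-membered ring. The dihydrofuran ring closes in a 5-exo-trig mode on the carbonyl carbon, whereas attack through the CH2 terminus would need a seven-membered ring. C2 and C3 form together: their cis relation follows from the cyclic transition state, in which the boryl-bearing vinyl carbon and the carbonyl oxygen both belong to the copper-bridged six-membered array and so end on the same face of the new ring, and their absolute (2R,3R) configuration comes from the chiral bisphosphine, which selects the aldehyde face while the remote side-chain centre is a bystander. The step needs Cu–B addition to the allene ahead of the aldehyde, γ-regioselectivity and cis selectivity; the first is the normal preference of phosphine–copper boryls, and the other two are secured by the ortho placement of the formyl group, which allows only the five-membered closure.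

Step 9
Reactants: 14 (1R)-1-[(2R,3R)-3-hydroxy-2-[1-(4,4,5,5-tetramethyl-1,3,2-dioxaborolan-2-yl)ethenyl]-2,3-dihydro-1-benzofuran-5-yl]ethyl 3-methylbutanoate; 9 isovaleric anhydride
Product: 15 (1R)-1-[(2R,3R)-3-(3-methylbutanoyloxy)-2-[1-(4,4,5,5-tetramethyl-1,3,2-dioxaborolan-2-yl)ethenyl]-2,3-dihydro-1-benzofuran-5-yl]ethyl 3-methylbutanoate
Conditions: (iPrCH2CO)2O (1.5 equiv), Et3N (2 equiv), DMAP (10 mol %), CH2Cl2, 0 °C
Reagents that add atoms: isovaleric anhydride 9, CC(C)CC(=O)OC(=O)CC(C)C
Why: DMAP-catalysed acylation of the benzylic secondary alcohol by the anhydride; the C3–O bond is not broken so the cis (2R,3R) arrangement is kept, the alkenyl boronate is inert, and the cold amine-buffered medium avoids acid-promoted dehydration to the benzofuran.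

Step 10
Reactants: 15 (1R)-1-[(2R,3R)-3-(3-methylbutanoyloxy)-2-[1-(4,4,5,5-tetramethyl-1,3,2-dioxaborolan-2-yl)ethenyl]-2,3-dihydro-1-benzofuran-5-yl]ethyl 3-methylbutanoate
Product: 16 (1R)-1-[(2S,3R)-2-(1-iodoethenyl)-3-(3-methylbutanoyloxy)-2,3-dihydro-1-benzofuran-5-yl]ethyl 3-methylbutanoate (cis)
Conditions: NaI (1.5 equiv), TsN(Cl)Na (chloramine-T, 1.5 equiv), THF/H2O (1:1), 0 °C to rt, dark; Na2S2O3 quench
Reagents that add atoms: sodium iodide, [Na+].[I-]
Why: Kabalka-type iododeboronation: TsN(Cl)Na oxidises iodide to an electrophilic iodine species that replaces the alkenyl C–B bond at the same carbon, and the near-neutral aqueous medium should spare both esters and the stereocentres, none of which takes part.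

Step 11
Reactants: 16 (1R)-1-[(2S,3R)-2-(1-iodoethenyl)-3-(3-methylbutanoyloxy)-2,3-dihydro-1-benzofuran-5-yl]ethyl 3-methylbutanoate
Product: 17 2-[(2R,3R)-3-(3-methylbutanoyloxy)-5-[(1R)-1-(3-methylbutanoyloxy)ethyl]-2,3-dihydro-1-benzofuran-2-yl]prop-2-enal (CNP0316116.1)
Conditions: Pd(PPh3)4 (5 mol %), CO (1–3 atm), Bu3SnH (1.1 equiv, slow addition), THF, 50 °C
Reagents that add atoms: carbon monoxide, [C-]#[O+]
Why: Palladium-catalysed reductive carbonylation (Baillargeon–Stille formylation): oxidative addition of the alkenyl iodide to zerovalent palladium, CO insertion to the acylpalladium and hydride transfer from Bu3SnH followed by reductive elimination give the enal, slow addition of the hydride under CO keeping direct reduction of the C–I bond in check, and the neutral medium leaves C2 and C3 as they are.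

**Compound list**

1 | 4'-hydroxyacetophenone | CC(=O)c1ccc(O)cc1 | starting material
2 | 1-[4-hydroxy-3-(hydroxymethyl)phenyl]ethan-1-one (5-acetylsalicyl alcohol, present as its magnesium salt) | CC(=O)c1ccc(O)c(CO)c1 | intermediate (not isolated)
3 | 5-acetyl-2-hydroxybenzaldehyde | CC(=O)c1ccc(O)c(C=O)c1 | intermediate
4 | propargyl bromide | C#CCBr | starting material
5 | 5-acetyl-2-(prop-2-yn-1-yloxy)benzaldehyde | CC(=O)c1ccc(OCC#C)c(C=O)c1 | intermediate
6 | 1-[3-(dimethoxymethyl)-4-(prop-2-yn-1-yloxy)phenyl]ethan-1-one | CC(=O)c1ccc(OCC#C)c(C(OC)OC)c1 | intermediate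
7 | (1R)-1-[3-(dimethoxymethyl)-4-(prop-2-yn-1-yloxy)phenyl]ethan-1-ol | C#CCOc1ccc([C@@H](C)O)cc1C(OC)OC | intermediate
8 | (1R)-1-[3-(dimethoxymethyl)-4-(propa-1,2-dien-1-yloxy)phenyl]ethan-1-ol | C=C=COc1ccc([C@@H](C)O)cc1C(OC)OC | intermediate
9 | isovaleric anhydride (3-methylbutanoic anhydride) | CC(C)CC(=O)OC(=O)CC(C)C | starting material
10 | (1R)-1-[3-(dimethoxymethyl)-4-(propa-1,2-dien-1-yloxy)phenyl]ethyl 3-methylbutanoate | C=C=COc1ccc([C@@H](C)OC(=O)CC(C)C)cc1C(OC)OC | intermediate
11 | (1R)-1-[3-formyl-4-(propa-1,2-dien-1-yloxy)phenyl]ethyl 3-methylbutanoate | C=C=COc1ccc([C@@H](C)OC(=O)CC(C)C)cc1C=O | intermediate (key-step precursor)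
12 | bis(pinacolato)diboron | CC1(C)OB(OC1(C)C)B1OC(C)(C)C(C)(C)O1 | starting material
13 | (1R)-1-[(2R,3R)-3-(pinacolboryloxy)-2-[1-(pinacolboryl)ethenyl]-2,3-dihydro-1-benzofuran-5-yl]ethyl 3-methylbutanoate (cis) | C=C(B1OC(C)(C)C(C)(C)O1)[C@H]1Oc2ccc([C@@H](C)OC(=O)CC(C)C)cc2[C@H]1OB1OC(C)(C)C(C)(C)O1 | intermediate (not isolated)
14 | (1R)-1-[(2R,3R)-3-hydroxy-2-[1-(4,4,5,5-tetramethyl-1,3,2-dioxaborolan-2-yl)ethenyl]-2,3-dihydro-1-benzofuran-5-yl]ethyl 3-methylbutanoate (cis) | C=C(B1OC(C)(C)C(C)(C)O1)[C@H]1Oc2ccc([C@@H](C)OC(=O)CC(C)C)cc2[C@H]1O | intermediate (key-step product)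
15 | (1R)-1-[(2R,3R)-3-(3-methylbutanoyloxy)-2-[1-(4,4,5,5-tetramethyl-1,3,2-dioxaborolan-2-yl)ethenyl]-2,3-dihydro-1-benzofuran-5-yl]ethyl 3-methylbutanoate (cis) | C=C(B1OC(C)(C)C(C)(C)O1)[C@H]1Oc2ccc([C@@H](C)OC(=O)CC(C)C)cc2[C@H]1OC(=O)CC(C)C | intermediate
16 | (1R)-1-[(2S,3R)-2-(1-iodoethenyl)-3-(3-methylbutanoyloxy)-2,3-dihydro-1-benzofuran-5-yl]ethyl 3-methylbutanoate (cis) | C=C(I)[C@H]1Oc2ccc([C@@H](C)OC(=O)CC(C)C)cc2[C@H]1OC(=O)CC(C)C | intermediate
17 | 2-[(2R,3R)-3-(3-methylbutanoyloxy)-5-[(1R)-1-(3-methylbutanoyloxy)ethyl]-2,3-dihydro-1-benzofuran-2-yl]prop-2-enal (cis) | C=C(C=O)[C@H]1Oc2ccc([C@@H](C)OC(=O)CC(C)C)cc2[C@H]1OC(=O)CC(C)C | target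

**Count**

Total steps: 11. Longest linear sequence: 11 steps (1 to 17).

**Steps most likely to fail**

Step 8 (carries the label). What may go wrong: poor facial selectivity at the aldehyde because the rigid bicyclic transition state blunts ligand control, copper–boryl addition to the formyl group instead of the allene, or protonation of the allylcopper before ring closure.

Fallback with known chemistry, from 11 back to 14. Pt(dba)2 (3 mol %), PCy3 (6 mol %) and B2pin2 12 in toluene at 50 °C should diborate the terminal C=C of the allene; this is platinum-catalysed allene diboration, terminal-selective with the bulky phosphine. It gives the (Z)-γ-aryloxy-2-boryl allylboronate F1. F1 cyclises in the flask by thermal intramolecular allylboration of the ortho aldehyde through a closed six-membered B–O-bridged transition state, hence again cis. This gives 13 together with the (2S,3S) O-boryl ether F2. Aqueous work-up gives 14 and the (2S,3S) hydroxy boronate F3. These are diastereomers because of the side-chain centre and are parted by preparative HPLC; 14 re-enters at step 9. The price is that the absolute configuration is no longer set by a catalyst and about half of the material is the unwanted isomer.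

Step 11. What may go wrong: hydride transfer before CO insertion (hydrodeiodination), conjugate reduction of the enal by the tin hydride, or phosphine-triggered conjugate addition–elimination that opens the ring at the C2–O1 bond of the product, which is an aryl ether of the Morita–Baylis–Hillman type.

Fallback, from 16 to 17. Stille coupling of 16 with Bu3SnCH2OH (Pd(PPh3)4, CuI, DMF, 45 °C) should bring in the carbon at the alcohol oxidation level and give the allylic alcohol F4. F4 is not a Michael acceptor and tolerates the catalyst. MnO2 in CH2Cl2 at rt then oxidises the primary allylic alcohol to the enal 17 under neutral, non-nucleophilic conditions.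

Step 10. What may go wrong: electrophilic iodination of the electron-rich arene at C7 competing with slow substitution at the hindered 1,1-disubstituted alkenyl boronate, or base-induced loss of the C3 ester towards the benzofuran.

Fallback, from 15 to 16. KHF2 in MeOH/H2O at rt converts the pinacol boronate into the potassium alkenyltrifluoroborate F5, a salt that can be freed of pinacol by crystallisation. It is the boron species on which NaI/TsN(Cl)Na iodination is fastest (THF/H2O, 0 °C, minutes), so ring iodination and elimination should not keep pace. The product is 16.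

**Further compounds**

F1 | step 8 | (1R)-1-[3-formyl-4-[(Z)-2,3-bis(4,4,5,5-tetramethyl-1,3,2-dioxaborolan-2-yl)prop-1-en-1-yloxy]phenyl]ethyl 3-methylbutanoate | O=Cc1cc([C@@H](C)OC(=O)CC(C)C)ccc1O/C=C(\CB1OC(C)(C)C(C)(C)O1)B1OC(C)(C)C(C)(C)O1
F2 | step 8 | (1R)-1-[(2S,3S)-3-(pinacolboryloxy)-2-[1-(pinacolboryl)ethenyl]-2,3-dihydro-1-benzofuran-5-yl]ethyl 3-methylbutanoate (cis) | C=C(B1OC(C)(C)C(C)(C)O1)[C@@H]1Oc2ccc([C@@H](C)OC(=O)CC(C)C)cc2[C@@H]1OB1OC(C)(C)C(C)(C)O1
F3 | step 8 | (1R)-1-[(2S,3S)-3-hydroxy-2-[1-(4,4,5,5-tetramethyl-1,3,2-dioxaborolan-2-yl)ethenyl]-2,3-dihydro-1-benzofuran-5-yl]ethyl 3-methylbutanoate (cis) | C=C(B1OC(C)(C)C(C)(C)O1)[C@@H]1Oc2ccc([C@@H](C)OC(=O)CC(C)C)cc2[C@@H]1O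
F4 | step 11 | (1R)-1-[(2R,3R)-2-(3-hydroxyprop-1-en-2-yl)-3-(3-methylbutanoyloxy)-2,3-dihydro-1-benzofuran-5-yl]ethyl 3-methylbutanoate (cis) | C=C(CO)[C@H]1Oc2ccc([C@@H](C)OC(=O)CC(C)C)cc2[C@H]1OC(=O)CC(C)C
F5 | step 10 | potassium trifluoro[1-[(2R,3R)-3-(3-methylbutanoyloxy)-5-[(1R)-1-(3-methylbutanoyloxy)ethyl]-2,3-dihydro-1-benzofuran-2-yl]ethenyl]borate (cis) | C=C([B-](F)(F)F)[C@H]1Oc2ccc([C@@H](C)OC(=O)CC(C)C)cc2[C@H]1OC(=O)CC(C)C.[K+]
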